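**Plan**

1. Locants are those of the cyclopenta[c]pyran core of the target (C1, O2, C3, C4, C4a, C5, C6, C7, C7a) and are used for the corresponding atoms of all intermediates. The retrosynthesis cuts, in this order: the isobutyl–C(=O) bond (thioester plus alkylzinc), C4–C4a (ring closure), O2–C3 (carbenoid O–H insertion), C1–C7a and C7–CH3 (aldol and conjugate addition on cyclopentenone), and the formyl carbon at chromone C3.
2. Enabling feature: the six-membered ring O2–C1–C7a–C4a–C4–C3 holds a tetrasubstituted, acceptor-substituted enol ether C3=C4 whose vinylic C4 is bonded to the ring-fusion carbon C4a, and C4a sits next to the methylene C5 of the five-membered ring. C4 can therefore be an alkenyl triflate (from a β-keto thioester hung on O2) and C4a=C5 a cyclopentene alkene, so that a 6-exo Heck closure delivers the heterocycle with C3=C4 already in place.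
3. Forward order: the 2-methoxychromone aldehyde is made first; a one-pot conjugate methylation/aldol on cyclopentenone builds the carbocycle with C7, C7a and C1; the helper ketone at C4a is turned into the C4a=C5 alkene; the O2–C3 ether is formed; the Heck reaction closes the dihydropyran; C5=C6 is reduced; the thioester becomes the isobutyl ketone.
4. Stereochemistry: C7 from the chiral copper catalyst; C7a (trans to the methyl group) and C1 (anti aldol) from the cyclic zinc enolate; C4a from C7a through the O2–C1 tether (cis ring fusion).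

Key step: step 13

Assumption: in step 6 the enantiomer of the chiral ligand is the one that gives the (3S)-configured zinc enolate; all later stereocenters follow from this centre.

**Route**

Step 1
Reactants: 1 1-(2-hydroxy-6-methylphenyl)ethan-1-one
Product: 2 4-hydroxy-5-methyl-2H-chromene-2-thione
Conditions: CS2, KOtBu (3 equiv), THF, 0 °C to rt; then 1 M HCl
Reagents that add atoms: carbon disulfide, S=C=S
Why: Thioacylation of the methyl ketone enolate by CS2 and ring closure of the phenol onto the dithiocarboxylate with loss of hydrogen sulfide is the standard Claisen-type entry to 4-hydroxychromene-2-thiones.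

Step 2
Reactants: 2 4-hydroxy-5-methyl-2H-chromene-2-thione
Product: 3 5-methyl-2-(methylsulfanyl)-4H-chromen-4-one
Conditions: MeI, K2CO3, acetone, rt
Reagents that add atoms: iodomethane, CI
Why: The ambident anion is alkylated at the soft sulfur (S-alkylation), which fixes the 4-oxo (chromone) tautomer and places a future leaving group at chromone C2.

Step 3
Reactants: 3 5-methyl-2-(methylsulfanyl)-4H-chromen-4-one
Product: 4 2-(methanesulfonyl)-5-methyl-4H-chromen-4-one
Conditions: mCPBA (2.2 equiv), CH2Cl2, 0 °C to rt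
Reagents that add atoms: 3-chloroperoxybenzoic acid, OOC(=O)c1cccc(Cl)c1
Why: Peracid oxidation of the sulfide to the sulfone makes the C2 substituent a good nucleofuge, and the electron-poor chromone alkene should not be epoxidized.

Step 4
Reactants: 4 2-(methanesulfonyl)-5-methyl-4H-chromen-4-one
Product: 5 2-methoxy-5-methyl-4H-chromen-4-one
Conditions: NaOMe (1.05 equiv), MeOH, 0 °C
Reagents that add atoms: sodium methoxide, C[O-].[Na+]
Why: Addition–elimination (nucleophilic vinylic substitution) of methoxide at C2 of the 2-sulfonylchromone should give the 2-methoxychromone regiospecifically, which avoids the O2/O4 ambiguity of methylating a 4-hydroxycoumarin.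

Step 5
Reactants: 5 2-methoxy-5-methyl-4H-chromen-4-one
Product: 7 2-methoxy-5-methyl-4-oxo-4H-chromene-3-carbaldehyde, via 3-lithiochromone 6 (not isolated)
Conditions: LiN(iPr)2, THF, −78 °C; then DMF, −78 °C; aq. NH4Cl
Reagents that add atoms: N,N-dimethylformamide, CN(C)C=O
Why: Directed deprotonation of the vinylic C3–H flanked by the carbonyl and methoxy groups, as known for 2-substituted chromones, followed by trapping with DMF is a directed lithiation–formylation.

Step 6
Reactants: 8 cyclopent-2-en-1-one; 7 2-methoxy-5-methyl-4-oxo-4H-chromene-3-carbaldehyde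
Product: 10 (2S,3S)-2-[(R)-hydroxy(2-methoxy-5-methyl-4-oxo-4H-chromen-3-yl)methyl]-3-methylcyclopentan-1-one, via zinc enolate 9 (not isolated)
Conditions: Me2Zn (1.5 equiv), (CuOTf)2·C6H6 (1 mol%), chiral peptide-based aryl phosphine ligand (2.4 mol%), toluene, −30 °C; then 7, −30 °C; aq. NH4Cl
Reagents that add atoms: dimethylzinc, C[Zn]C
Why: In this tandem copper-catalysed asymmetric conjugate addition–aldol reaction the ligand sets C7, the aldehyde approaches the cyclic (E)-zinc enolate anti to the new methyl group (C7a, 2,3-trans), and the closed chair transition state of the (E)-enolate should give the anti carbinol (C1, R).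

Step 7
Reactants: 10 (2S,3S)-2-[(R)-hydroxy(2-methoxy-5-methyl-4-oxo-4H-chromen-3-yl)methyl]-3-methylcyclopentan-1-one
Product: 12 (4S,5S)-5-[(R)-hydroxy(2-methoxy-5-methyl-4-oxo-4H-chromen-3-yl)methyl]-4-methylcyclopent-1-en-1-yl trifluoromethanesulfonate, via dilithium alkoxide enolate 11 (not isolated)
Conditions: LiN(SiMe3)2 (2.2 equiv), THF, −78 °C; then N-(5-chloropyridin-2-yl)triflimide (1.1 equiv), −78 to −40 °C; aq. NH4Cl
Reagents that add atoms: N-(5-chloropyridin-2-yl)-1,1,1-trifluoro-N-(trifluoromethanesulfonyl)methanesulfonamide, FC(F)(F)S(=O)(=O)N(c1ccc(Cl)cn1)S(=O)(=O)C(F)(F)F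
Why: Excess amide base forms the lithium alkoxide (which suppresses β-elimination) and, kinetically, the less substituted C5 enolate, which is O-sulfonylated to the enol triflate while the alkoxide should stay untouched (kinetic enol triflate formation).

Step 8
Reactants: 12 (4S,5S)-5-[(R)-hydroxy(2-methoxy-5-methyl-4-oxo-4H-chromen-3-yl)methyl]-4-methylcyclopent-1-en-1-yl trifluoromethanesulfonate
Product: 13 3-{(R)-hydroxy[(1R,5S)-5-methylcyclopent-2-en-1-yl]methyl}-2-methoxy-5-methyl-4H-chromen-4-one
Conditions: Pd(OAc)2 (5 mol%), PPh3 (10 mol%), Bu3N (3 equiv), HCO2H (2 equiv), DMF, 60 °C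
Reagents that add atoms: none
Why: Palladium-catalysed formate reduction of the enol triflate replaces OTf by H, so the helper oxygen at C4a is removed and the C4a=C5 alkene needed for the ring closure remains, with no stereocenter touched.

Step 9
Reactants: 14 2,2,6-trimethyl-4H-1,3-dioxin-4-one
Product: 16 S-ethyl 3-oxobutanethioate, via acetylketene 15 (not isolated)
Conditions: EtSH (3 equiv), toluene, sealed tube, 110 °C
Reagents that add atoms: ethanethiol, CCS
Why: Thermal retro-[4+2] cleavage of the dioxinone releases acetylketene, which the thiol traps as the β-keto thioester (acylketene acylation).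

Step 10
Reactants: 16 S-ethyl 3-oxobutanethioate
Product: 17 S-ethyl 2-diazo-3-oxobutanethioate
Conditions: 4-acetamidobenzenesulfonyl azide, Et3N, MeCN, 0 °C to rt
Reagents that add atoms: 4-acetamidobenzenesulfonyl azide, CC(=O)Nc1ccc(cc1)S(=O)(=O)N=[N+]=[N-]
Why: Regitz diazo transfer to the activated methylene of a β-keto thioester.

Step 11
Reactants: 13 3-{(R)-hydroxy[(1R,5S)-5-methylcyclopent-2-en-1-yl]methyl}-2-methoxy-5-methyl-4H-chromen-4-one; 17 S-ethyl 2-diazo-3-oxobutanethioate
Product: 18 S-ethyl 2-{(R)-(2-methoxy-5-methyl-4-oxo-4H-chromen-3-yl)[(1R,5S)-5-methylcyclopent-2-en-1-yl]methoxy}-3-oxobutanethioate (both epimers at the thioester α-carbon)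
Conditions: 17 (1.5 equiv, slow addition), Rh2(OAc)4 (2 mol%), CH2Cl2, 40 °C
Reagents that add atoms: none
Why: The rhodium carbenoid from 17 inserts into the O–H bond of the hindered secondary alcohol (O–H insertion), which forms the O2–C3 ether with retention at C1; the new α-carbon is epimerizable and becomes sp2 in the next step.

Step 12
Reactants: 18 S-ethyl 2-{(R)-(2-methoxy-5-methyl-4-oxo-4H-chromen-3-yl)[(1R,5S)-5-methylcyclopent-2-en-1-yl]methoxy}-3-oxobutanethioate
Product: 19 S-ethyl (2Z)-2-{(R)-(2-methoxy-5-methyl-4-oxo-4H-chromen-3-yl)[(1R,5S)-5-methylcyclopent-2-en-1-yl]methoxy}-3-[(trifluoromethanesulfonyl)oxy]but-2-enethioate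
Conditions: PhNTf2 (1.2 equiv), Cs2CO3 (1.5 equiv), DMF, 0 °C to rt
Reagents that add atoms: 1,1,1-trifluoro-N-phenyl-N-(trifluoromethanesulfonyl)methanesulfonamide, FC(F)(F)S(=O)(=O)N(c1ccccc1)S(=O)(=O)C(F)(F)F
Why: The β-keto thioester enolizes only between its two carbonyl groups and is O-triflated on the ketone oxygen (enol triflate formation); the non-chelated caesium enolate in DMF should place the triflate trans to the thioester and thus cis to the ether oxygen.

Step 13
Reactants: 19 S-ethyl (2Z)-2-{(R)-(2-methoxy-5-methyl-4-oxo-4H-chromen-3-yl)[(1R,5S)-5-methylcyclopent-2-en-1-yl]methoxy}-3-[(trifluoromethanesulfonyl)oxy]but-2-enethioate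
Product: 20 S-ethyl (1R,4aS,7S,7aR)-1-(2-methoxy-5-methyl-4-oxo-4H-chromen-3-yl)-4,7-dimethyl-1,4a,7,7a-tetrahydrocyclopenta[c]pyran-3-carbothioate
Conditions: Pd(OAc)2 (10 mol%), PPh3 (30 mol%), 1,2,2,6,6-pentamethylpiperidine (2 equiv), MeCN, 80 °C
Reagents that add atoms: none
Why: Zerovalent palladium (formed in situ from Pd(OAc)2 and PPh3) adds oxidatively into the C4–OTf bond of 19, the cationic alkenylpalladium species inserts the cyclopentene C4a=C5 bond in a syn fashion to form the C4–C4a bond, and syn β-hydride elimination toward C6 releases 20 and a palladium hydride that the amine base turns over. The closest known reaction type is the intramolecular Heck reaction of alkenyl triflates with cycloalkenes, which is well established for six-membered ring closure. The dihydropyran ring (O2, C1, C7a, C4a, C4, C3) closes in the 6-exo-trig mode, with the ether O2–C1 as the tether. The only new stereocenter, C4a, is controlled by the adjacent C7a: the tether can deliver the alkenylpalladium unit only to the alkene face that bears C1, so H-4a ends cis to H-7a (cis ring fusion), while C4 stays sp2 and the tetrasubstituted C3=C4 enol ether with its methyl and thioester groups arrives intact. The step needs 6-exo over 7-endo closure (ring size), a triflate cis to O2 (the (Z)-isomer from step 12; a donor–acceptor alkenylpalladium of this type can also equilibrate its geometry before insertion), elimination toward C6 and not C4a (the hydrogen at C4a is anti to palladium), and no later migration of the C5=C6 bond toward C7 (hindered amine base, cationic triflate pathway, immediate reduction in step 14).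

Step 14
Reactants: 20 S-ethyl (1R,4aS,7S,7aR)-1-(2-methoxy-5-methyl-4-oxo-4H-chromen-3-yl)-4,7-dimethyl-1,4a,7,7a-tetrahydrocyclopenta[c]pyran-3-carbothioate
Product: 21 S-ethyl (1R,4aS,7S,7aR)-1-(2-methoxy-5-methyl-4-oxo-4H-chromen-3-yl)-4,7-dimethyl-1,4a,5,6,7,7a-hexahydrocyclopenta[c]pyran-3-carbothioate
Conditions: 2-nitrobenzenesulfonohydrazide (5 equiv), Et3N, CH2Cl2, rt
Reagents that add atoms: none
Why: Diimide generated in the flask reduces the strained cis-disubstituted C5=C6 alkene by concerted syn hydrogen transfer (diimide reduction) and should leave the tetrasubstituted acceptor-substituted C3=C4 alkene, the chromone and the thioester untouched.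

Step 15
Reactants: 21 S-ethyl (1R,4aS,7S,7aR)-1-(2-methoxy-5-methyl-4-oxo-4H-chromen-3-yl)-4,7-dimethyl-1,4a,5,6,7,7a-hexahydrocyclopenta[c]pyran-3-carbothioate
Product: 22 3-[(1R,4aS,7S,7aR)-4,7-dimethyl-3-(3-methylbutanoyl)-1,4a,5,6,7,7a-hexahydrocyclopenta[c]pyran-1-yl]-2-methoxy-5-methyl-4H-chromen-4-one
Conditions: iBuZnBr (2 equiv, 0.5 M in THF), PdCl2(PPh3)2 (5 mol%), toluene/THF, rt; aq. NH4Cl
Reagents that add atoms: isobutylzinc bromide, CC(C)C[Zn]Br
Why: Fukuyama coupling (insertion of zerovalent palladium into the acyl–sulfur bond, transmetalation from the alkylzinc, reductive elimination) should give the isobutyl ketone under conditions that spare the 2-methoxychromone, which would not tolerate a Grignard or organolithium reagent.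

**Compound list**

1 | 1-(2-hydroxy-6-methylphenyl)ethan-1-one | CC(=O)c1c(C)cccc1O | starting material
2 | 4-hydroxy-5-methyl-2H-chromene-2-thione | Cc1cccc2oc(=S)cc(O)c12 | intermediate
3 | 5-methyl-2-(methylsulfanyl)-4H-chromen-4-one | CSc1cc(=O)c2c(C)cccc2o1 | intermediate
4 | 2-(methanesulfonyl)-5-methyl-4H-chromen-4-one | CS(=O)(=O)c1cc(=O)c2c(C)cccc2o1 | intermediate
5 | 2-methoxy-5-methyl-4H-chromen-4-one | COc1cc(=O)c2c(C)cccc2o1 | intermediate
6 | 3-lithio-2-methoxy-5-methyl-4H-chromen-4-one | COc1oc2cccc(C)c2c(=O)c1[Li] | intermediate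
7 | 2-methoxy-5-methyl-4-oxo-4H-chromene-3-carbaldehyde | COc1oc2cccc(C)c2c(=O)c1C=O | intermediate
8 | cyclopent-2-en-1-one | O=C1C=CCC1 | starting material
9 | methylzinc (3S)-3-methylcyclopent-1-en-1-olate | C[Zn]OC1=C[C@@H](C)CC1 | intermediate
10 | (2S,3S)-2-[(R)-hydroxy(2-methoxy-5-methyl-4-oxo-4H-chromen-3-yl)methyl]-3-methylcyclopentan-1-one | COc1oc2cccc(C)c2c(=O)c1[C@H](O)[C@@H]3[C@@H](C)CCC3=O | intermediate
11 | lithium (4S,5S)-5-[(R)-(lithiooxy)(2-methoxy-5-methyl-4-oxo-4H-chromen-3-yl)methyl]-4-methylcyclopent-1-en-1-olate | COc1oc2cccc(C)c2c(=O)c1[C@H](O[Li])[C@@H]3[C@@H](C)CC=C3O[Li] | intermediate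
12 | (4S,5S)-5-[(R)-hydroxy(2-methoxy-5-methyl-4-oxo-4H-chromen-3-yl)methyl]-4-methylcyclopent-1-en-1-yl trifluoromethanesulfonate | COc1oc2cccc(C)c2c(=O)c1[C@H](O)[C@@H]3[C@@H](C)CC=C3OS(=O)(=O)C(F)(F)F | intermediate
13 | 3-{(R)-hydroxy[(1R,5S)-5-methylcyclopent-2-en-1-yl]methyl}-2-methoxy-5-methyl-4H-chromen-4-one | COc1oc2cccc(C)c2c(=O)c1[C@H](O)[C@@H]3[C@@H](C)CC=C3 | intermediate
14 | 2,2,6-trimethyl-4H-1,3-dioxin-4-one | CC1=CC(=O)OC(C)(C)O1 | starting material
15 | acetylketene (but-1-ene-1,3-dione) | CC(=O)C=C=O | intermediate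
16 | S-ethyl 3-oxobutanethioate | CCSC(=O)CC(C)=O | intermediate
17 | S-ethyl 2-diazo-3-oxobutanethioate | CCSC(=O)C(=[N+]=[N-])C(C)=O | intermediate
18 | S-ethyl 2-{(R)-(2-methoxy-5-methyl-4-oxo-4H-chromen-3-yl)[(1R,5S)-5-methylcyclopent-2-en-1-yl]methoxy}-3-oxobutanethioate (both epimers at the thioester α-carbon) | COc1oc2cccc(C)c2c(=O)c1[C@H](OC(C(C)=O)C(=O)SCC)[C@@H]3[C@@H](C)CC=C3 | intermediate
19 | S-ethyl (2Z)-2-{(R)-(2-methoxy-5-methyl-4-oxo-4H-chromen-3-yl)[(1R,5S)-5-methylcyclopent-2-en-1-yl]methoxy}-3-[(trifluoromethanesulfonyl)oxy]but-2-enethioate | COc1oc2cccc(C)c2c(=O)c1[C@H](O/C(C(=O)SCC)=C(/C)OS(=O)(=O)C(F)(F)F)[C@@H]3[C@@H](C)CC=C3 | intermediate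
20 | S-ethyl (1R,4aS,7S,7aR)-1-(2-methoxy-5-methyl-4-oxo-4H-chromen-3-yl)-4,7-dimethyl-1,4a,7,7a-tetrahydrocyclopenta[c]pyran-3-carbothioate | COc1oc2cccc(C)c2c(=O)c1[C@@H]1OC(C(=O)SCC)=C(C)[C@H]2C=C[C@H](C)[C@H]21 | intermediate
21 | S-ethyl (1R,4aS,7S,7aR)-1-(2-methoxy-5-methyl-4-oxo-4H-chromen-3-yl)-4,7-dimethyl-1,4a,5,6,7,7a-hexahydrocyclopenta[c]pyran-3-carbothioate | COc1oc2cccc(C)c2c(=O)c1[C@@H]1OC(C(=O)SCC)=C(C)[C@H]2CC[C@H](C)[C@H]21 | intermediate
22 | 3-[(1R,4aS,7S,7aR)-4,7-dimethyl-3-(3-methylbutanoyl)-1,4a,5,6,7,7a-hexahydrocyclopenta[c]pyran-1-yl]-2-methoxy-5-methyl-4H-chromen-4-one | COc1oc2cccc(C)c2c(=O)c1[C@@H]1OC(C(=O)CC(C)C)=C(C)[C@H]2CC[C@H](C)[C@H]21 | target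

**Summary**

Total step count: 15. Longest linear sequence: 13 steps (steps 1–8 and 11–15); steps 9 and 10 make the diazo thioester in a side branch.

**Steps most likely to fail, with fallbacks**

Step 13 (ring closure). The closure may stall because the triflate geometry does not allow the ring to form, because zerovalent palladium inserts into the acyl–sulfur bond of the thioester, or because the new C5=C6 bond migrates toward C7 and erases that stereocenter. The fallback closes the same bond by a radical and sets out from 18. Treatment of 18 with Ph3PBr2 and Et3N in CH2Cl2 would give the alkenyl bromide S-ethyl 3-bromo-2-{(R)-(2-methoxy-5-methyl-4-oxo-4H-chromen-3-yl)[(1R,5S)-5-methylcyclopent-2-en-1-yl]methoxy}but-2-enethioate F1 as either or both geometric isomers. F1 would then be treated with Bu3SnH and AIBN in benzene at 80 °C under slow addition. The alkenyl radical at C4 inverts rapidly, so the alkene geometry does not matter; it should add 6-exo to C4a on the face fixed by C7a, and the C5 radical is reduced by the stannane. This returns to the route at 21 and bypasses 19, 20 and the diimide step.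

Step 6 (conjugate addition–aldol). The zinc enolate may add to the aldehyde with poor facial selectivity at the carbinol carbon, or may attack C2 of the chromone with loss of methoxide. The fallback separates the two events and sets out from 8. The zinc enolate from the same copper-catalysed methyl addition would be trapped with Me3SiCl as trimethyl{[(3S)-3-methylcyclopent-1-en-1-yl]oxy}silane F2. F2 would be exchanged with Bu2BOTf in CH2Cl2 at −78 °C to the boron enolate dibutyl{[(3S)-3-methylcyclopent-1-en-1-yl]oxy}borane F3, and F3 combined with 7 at −78 °C. The short boron–oxygen bonds of the boron aldol reaction tighten the chair transition state of the (E)-enolate, which should raise the anti selectivity. The sequence comes back to the route at 10.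

Step 7 (enol triflate next to a free carbinol). The lithium aldolate may fragment by retro-aldol cleavage, or the alkoxide may be sulfonylated in competition with the enolate. The fallback protects the hydroxyl group and sets out from 10. Silylation with Et3SiOTf and 2,6-lutidine would give (2S,3S)-2-[(R)-(2-methoxy-5-methyl-4-oxo-4H-chromen-3-yl)(triethylsilyloxy)methyl]-3-methylcyclopentan-1-one F4. Kinetic enolization with KN(SiMe3)2 at −78 °C and trapping with PhNTf2 would give (4S,5S)-5-[(R)-(2-methoxy-5-methyl-4-oxo-4H-chromen-3-yl)(triethylsilyloxy)methyl]-4-methylcyclopent-1-en-1-yl trifluoromethanesulfonate F5. Formate reduction with Pd(OAc)2, PPh3, Bu3N and HCO2H would give 2-methoxy-5-methyl-3-{(R)-[(1R,5S)-5-methylcyclopent-2-en-1-yl](triethylsilyloxy)methyl}-4H-chromen-4-one F6. Desilylation with Bu4NF buffered with AcOH comes back to the route at 13.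

**Further compounds**

F1 | step 13 | S-ethyl 3-bromo-2-{(R)-(2-methoxy-5-methyl-4-oxo-4H-chromen-3-yl)[(1R,5S)-5-methylcyclopent-2-en-1-yl]methoxy}but-2-enethioate (E/Z mixture) | COc1oc2cccc(C)c2c(=O)c1[C@H](OC(C(=O)SCC)=C(C)Br)[C@@H]3[C@@H](C)CC=C3
F2 | step 6 | trimethyl{[(3S)-3-methylcyclopent-1-en-1-yl]oxy}silane | C[Si](C)(C)OC1=C[C@@H](C)CC1
F3 | step 6 | dibutyl{[(3S)-3-methylcyclopent-1-en-1-yl]oxy}borane | CCCCB(CCCC)OC1=C[C@@H](C)CC1
F4 | step 7 | (2S,3S)-2-[(R)-(2-methoxy-5-methyl-4-oxo-4H-chromen-3-yl)(triethylsilyloxy)methyl]-3-methylcyclopentan-1-one | COc1oc2cccc(C)c2c(=O)c1[C@H](O[Si](CC)(CC)CC)[C@@H]3[C@@H](C)CCC3=O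
F5 | step 7 | (4S,5S)-5-[(R)-(2-methoxy-5-methyl-4-oxo-4H-chromen-3-yl)(triethylsilyloxy)methyl]-4-methylcyclopent-1-en-1-yl trifluoromethanesulfonate | COc1oc2cccc(C)c2c(=O)c1[C@H](O[Si](CC)(CC)CC)[C@@H]3[C@@H](C)CC=C3OS(=O)(=O)C(F)(F)F
F6 | step 7 | 2-methoxy-5-methyl-3-{(R)-[(1R,5S)-5-methylcyclopent-2-en-1-yl](triethylsilyloxy)methyl}-4H-chromen-4-one | COc1oc2cccc(C)c2c(=O)c1[C@H](O[Si](CC)(CC)CC)[C@@H]3[C@@H](C)CC=C3
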